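Remark on the chemistry: the SMILES has no stereocentre and the target, 2,3,4,6-tetrabromo-1-methyl-1H-indole, is achiral, so no enantiomer has to be chosen; the route is planned for this constitution.

## The problem

The target is a planar N-methylindole in which C2 and C3 of the pyrrole ring and C4 and C6 of the benzo ring carry bromine, while C5 and C7 carry hydrogen. No ring resists closure and there is no stereocentre; the whole difficulty is regiocontrol over four C–Br bonds. C3 and C2 are the indole's own nucleophilic carbons and take bromine readily. C4 and C6 are both meta to the ring nitrogen (through C7a) and are the benzo positions an electrophile reaches last; bromination of a 1-methylindole beyond C2/C3 goes on to C5 and C6 and leads to the 2,3,5,6-isomer. The benzo pattern is therefore usually bought in a pre-brominated benzene and the pyrrole ring built onto it, so aryl bromides must be carried through nitro reductions, condensations or metal-mediated ring closures. The feature that offers a way out is the C5–H bond: C5 is the one benzo carbon ortho to both C4 and C6, its para position is the blocked ring-fusion carbon C7a, and C7 is meta to it, so a removable donor on C5 would activate exactly the two benzo carbons that must be brominated. Once in place, the bromines limit what can follow: the C2–Br bond of a 2-bromoindole does not tolerate Pd(0), organolithiums, hydrogenolysis or hot mineral acid, and the C3 and C4 bromines sit in a peri relationship. C7, ortho to the ring nitrogen, must stay untouched.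

## Retrosynthesis

**Target 6 to amine 5 (C5–H back to C5–NH2).** An amino group is added retrosynthetically at C5; in the forward direction the C5–N bond is cut and replaced by C–H through the diazonium ion. NH2 is preferred to OH on C5 because a phenol would have to be removed by triflation and Pd/hydride reduction, which four C–Br bonds would not survive. It is preferred to a donor on C7 (ortho to C6, para to C4) because 5-substituted indoles are commodity compounds and C7 substituents clash with the N-methyl group. Compound 5 is no simpler than 6 in itself, but it turns all four brominated carbons into the most nucleophilic carbons of the molecule. The forward reaction must diazotise a weakly basic amine flanked by two bromines and reduce the diazonium ion without metals or strong acid.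

**Amine 5 to amine 3 (C2–Br, C3–Br, C4–Br and C6–Br, all four at once).** With the C5 donor present, the pyrrole ring's own bias accounts for C3 and C2 and the amino group for C4 and C6, so every C–Br bond can come from one electrophilic reagent in one flask, via tribromide 4. The precursor 3 (1-methyl-1H-indol-5-amine, C9H10N2) has no halogen at all. The forward reaction must achieve four regioselective substitutions without oxidising the aminoindole at nitrogen and must stop before C7. Cutting only the C4/C6 bromines here and the C2/C3 bromines earlier is kept as the fallback, since it costs two more steps.

**Amine 3 to nitroindole 2 to 5-nitro-1H-indole 1 (nitro reduction; N1–CH3).** 5-Nitroindole 1 is a bulk chemical. Methylation is placed first, when the indole N–H is the only N–H. Reduction is placed before any bromine is present, so that catalytic hydrogenation can be used without risk to C–Br bonds.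

## Roads not taken

**Alternative 1:** (the obvious route) Cut N–CH3, C2–Br and C3–Br back to 4,6-dibromo-1H-indole A1. Forward: N-methylation to 4,6-dibromo-1-methyl-1H-indole A2, then double bromination with NBS at C3 and C2. This is short and reliable if A1 is bought. However, A1 is a speciality compound whose benzo pattern must itself be carried from a pre-brominated nitrotoluene such as 2,4-dibromo-6-nitrotoluene A3 through a Leimgruber–Batcho sequence, with a nitro reduction that must spare two aryl bromides. The regiochemical problem is only moved upstream. The chosen plan makes all four C–Br bonds in one operation on a halogen-free commodity indole.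

**Alternative 2:** Cut N1–C7a and replace C2–Br by an ester. Forward: 2,4-dibromobenzaldehyde A4 is condensed with an azidoacetate ester to methyl (Z)-2-azido-3-(2,4-dibromophenyl)acrylate A5. Hemetsberger–Knittel thermolysis (nitrene insertion into the only free ortho C–H) gives methyl 4,6-dibromo-1H-indole-2-carboxylate A6. N-methylation and saponification give 4,6-dibromo-1-methyl-1H-indole-2-carboxylic acid A7, and NBS then brominates C3 and replaces CO2H at C2 by ipso-bromodecarboxylation. The attraction is that the ester the annulation needs becomes the leaving group for C2–Br. Against it: five to six steps, a thermolysed vinyl azide, an ipso attack at C2 of an indole already deactivated by three bromines, and benzo bromines that are still bought.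

**Alternative 3:** Cut N1–C2. Forward: 3,5-dibromo-2-(2,2-dibromovinyl)-N-methylaniline A8 undergoes copper-catalysed intramolecular C–N coupling to 2,4,6-tribromo-1-methyl-1H-indole A9, followed by NBS at C3. The coupling would have to pick one vinyl C–Br over two aryl C–Br bonds and over the C2–Br bond of its own product. A8 also needs an ortho-aminobenzaldehyde with the dibromo pattern already in place, which has no short commercial source. The chosen plan uses no metal once a bromine is present.

Key step: step 3

## Route

**Step 1**
Reactants: 1 5-nitro-1H-indole
Product: 2 1-methyl-5-nitro-1H-indole
Conditions: MeI (1.2 equiv), K2CO3 (1.5 equiv), DMF, rt to 40 °C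
Reagents that add atoms: iodomethane, CI
Why: SN2 N-alkylation of the indolide anion; the 5-nitro group makes N–H acidic enough for K2CO3 in DMF and suppresses C3 alkylation.

**Step 2**
Reactants: 2 1-methyl-5-nitro-1H-indole
Product: 3 1-methyl-1H-indol-5-amine
Conditions: H2 (1 atm), 10% Pd/C, EtOAc–EtOH, rt; filtered and concentrated under Ar, used at once
Reagents that add atoms: none
Why: Heterogeneous catalytic hydrogenation of an aromatic nitro group; no halogen is present yet, so hydrogenolysis cannot interfere, and the indole C2=C3 bond is not reduced under neutral conditions.

**Step 3**
Reactants: 3 1-methyl-1H-indol-5-amine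
Product: 5 2,3,4,6-tetrabromo-1-methyl-1H-indol-5-amine, via 3,4,6-tribromo-1-methyl-1H-indol-5-amine 4 (not isolated)
Conditions: NBS (4.05 equiv, in portions), DMF, −40 °C to rt, dark, Ar; then aq. Na2S2O3
Reagents that add atoms: N-bromosuccinimide, O=C1CCC(=O)N1Br
Why: Four consecutive electrophilic aromatic substitutions by NBS, each through a Wheland intermediate, are expected: the enamine carbon C3 and the two carbons ortho to the C5 amino group (C4 and C6) react first and converge on tribromide 4, and the last equivalent brominates C2, the normal second site of a 3-bromo-1-methylindole (attack at C3 to a 3,3-dibromoindoleninium ion, 1,2-shift of bromine to C2 and loss of the C2 proton, or direct attack at C2). The closest known reaction types are the ortho,ortho-dibromination of para-substituted anilines with NBS in DMF and the 2,3-dibromination of 1-methylindoles with two equivalents of NBS; here both are run in one flask. No ring is closed and no stereocentre is formed. The selectivity needed is C4 and C6 over C7 on the benzo ring: the amino group on C5 is ortho to C4 and C6, its para carbon C7a is quaternary, and C7 is meta to it and lies between C6–Br and the N-methyl group, so C7 should be the least activated and most hindered C–H of the molecule. Because NBS gives succinimide and not HBr, the amine stays unprotonated and keeps directing until both ortho positions are filled. Addition in portions at −40 °C keeps the concentration of electrophilic bromine low while the substrate is most easily oxidised; once C4 and C6 carry bromine the amine is flanked, less basic and harder to oxidise, so the slower C2 bromination can be finished at room temperature. The stoichiometry and the thiosulfate quench guard against a fifth bromination at C7 and return any N–Br species to N–H.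

**Step 4**
Reactants: 5 2,3,4,6-tetrabromo-1-methyl-1H-indol-5-amine
Product: 6 2,3,4,6-tetrabromo-1-methyl-1H-indole
Conditions: t-BuONO (1.5 equiv), 50% aq. H3PO2 (excess), THF, 0 °C to rt
Reagents that add atoms: none
Why: Hydrodediazoniation: tert-butyl nitrite diazotises the weakly basic, ortho,ortho-dibrominated amine in organic solvent, and hypophosphorous acid reduces the diazonium ion by a radical chain (the C5 aryl radical takes H from a P–H bond) at or below room temperature, which should leave aryl and heteroaryl C–Br bonds intact. The classical conversion of 2,4,6-tribromoaniline into 1,3,5-tribromobenzene is the model.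

## Compound list

1 | 5-nitro-1H-indole | O=[N+]([O-])c1ccc2[nH]ccc2c1 | starting material
2 | 1-methyl-5-nitro-1H-indole | Cn1ccc2cc([N+](=O)[O-])ccc21 | intermediate
3 | 1-methyl-1H-indol-5-amine | Cn1ccc2cc(N)ccc21 | intermediate
4 | 3,4,6-tribromo-1-methyl-1H-indol-5-amine | Cn1cc(Br)c2c(Br)c(N)c(Br)cc21 | intermediate
5 | 2,3,4,6-tetrabromo-1-methyl-1H-indol-5-amine | Cn1c(Br)c(Br)c2c(Br)c(N)c(Br)cc21 | intermediate
6 | 2,3,4,6-tetrabromo-1-methyl-1H-indole | Cn1c(Br)c(Br)c2c(Br)cc(Br)cc21 | target

## Step count and risks

Total step count: 4. Longest linear sequence: 4 (fully linear; 2 and 3 are also catalogue compounds, so the sequence can be entered later).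

**Step 3 (key step).** The most likely failure is oxidation at nitrogen during the first equivalents of NBS: N-bromination followed by oxidative coupling to azo or quinoid material, because the substrate is a para-diamine-type electron-rich arene. A second failure mode is loss of stoichiometric control at the end, with incomplete C2 bromination or a fifth bromination at C7. The fallback separates the two directing effects and sets the pyrrole bromines while the ring is still electron-poor. It sets out from 2: NBS (2.2 equiv, DMF, rt to 50 °C) should give 2,3-dibromo-1-methyl-5-nitro-1H-indole F1, on which oxidation cannot compete. Iron powder in AcOH–EtOH at 60 °C should reduce the nitro group without touching C–Br and give 2,3-dibromo-1-methyl-1H-indol-5-amine F2, which the two bromines make harder to oxidise. NBS (2.0 equiv, DMF, 0 °C) then only has to fill the two ortho positions and returns to the route at 5.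

**Step 4.** Diazotisation of the hindered, weakly basic amine may be incomplete. The diazonium ion may be captured by water or couple before hydrogen transfer. The aqueous acid may start hydrolysis at C2–Br. The fallback decouples diazotisation from reduction. It sets out from 5: NOBF4 in MeCN at −30 °C, a much stronger nitrosating agent under anhydrous conditions, followed by precipitation with ether should give 2,3,4,6-tetrabromo-1-methyl-1H-indole-5-diazonium tetrafluoroborate F3 as an isolable salt. Separate reduction with H3PO2 and catalytic Cu2O at 0 °C, with bicarbonate work-up, returns to the route at 6.

**Step 2.** The reduction itself is safe; the risk is air oxidation of the electron-rich amine 3 during filtration and concentration, which would carry coloured oxidised material into the key step. The fallback sets out from 2: hydrogenation in the presence of Boc2O traps the amine as tert-butyl (1-methyl-1H-indol-5-yl)carbamate F4, a storable compound that can be purified. HCl in dioxane then gives 1-methyl-1H-indol-5-aminium chloride F5, a shelf-stable salt. Neutralisation with NaHCO3 in the DMF of step 3 just before NBS addition returns to the route at 3.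

## Further compounds

F1 | step 3 | 2,3-dibromo-1-methyl-5-nitro-1H-indole | Cn1c(Br)c(Br)c2cc([N+](=O)[O-])ccc21
F2 | step 3 | 2,3-dibromo-1-methyl-1H-indol-5-amine | Cn1c(Br)c(Br)c2cc(N)ccc21
F3 | step 4 | 2,3,4,6-tetrabromo-1-methyl-1H-indole-5-diazonium tetrafluoroborate | Cn1c(Br)c(Br)c2c(Br)c([N+]#N)c(Br)cc21.F[B-](F)(F)F
F4 | step 2 | tert-butyl (1-methyl-1H-indol-5-yl)carbamate | Cn1ccc2cc(NC(=O)OC(C)(C)C)ccc21
F5 | step 2 | 1-methyl-1H-indol-5-aminium chloride | Cn1ccc2cc([NH3+])ccc21.[Cl-]
A1 | alternative 1 | 4,6-dibromo-1H-indole | Brc1cc(Br)c2cc[nH]c2c1
A2 | alternative 1 | 4,6-dibromo-1-methyl-1H-indole | Cn1ccc2c(Br)cc(Br)cc21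
A3 | alternative 1 | 2,4-dibromo-6-nitrotoluene | Cc1c(Br)cc(Br)cc1[N+](=O)[O-]
A4 | alternative 2 | 2,4-dibromobenzaldehyde | O=Cc1ccc(Br)cc1Br
A5 | alternative 2 | methyl (Z)-2-azido-3-(2,4-dibromophenyl)acrylate | COC(=O)/C(N=[N+]=[N-])=C/c1ccc(Br)cc1Br
A6 | alternative 2 | methyl 4,6-dibromo-1H-indole-2-carboxylate | COC(=O)c1cc2c(Br)cc(Br)cc2[nH]1
A7 | alternative 2 | 4,6-dibromo-1-methyl-1H-indole-2-carboxylic acid | Cn1c(C(=O)O)cc2c(Br)cc(Br)cc21
A8 | alternative 3 | 3,5-dibromo-2-(2,2-dibromovinyl)-N-methylaniline | CNc1cc(Br)cc(Br)c1C=C(Br)Br
A9 | alternative 3 | 2,4,6-tribromo-1-methyl-1H-indole | Cn1c(Br)cc2c(Br)cc(Br)cc21
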